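## Retrosynthetic overview
1. The C6 side chain is carried as an alk-1-ynyl group and saturated last with diimide. The propanoic acid is carried as a C3 allyl group (hydroboration, then oxidation).
2. The C3–allyl bond comes from axial Hosomi–Sakurai attack on the cyclic peroxycarbenium ion. The slim alkynyl group sits axial at C6, so C6 controls C3.
3. The 1,2-dioxane comes from a three-atom ring expansion (3 → 6) of an enantioenriched 2-alkynyl-2-methylcyclopropyl methyl ketone with H2O2. The C1–C2 bond breaks with inversion at the quaternary carbon, and the OOH group then closes on the ketone.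
4. The cyclopropane comes from asymmetric carbene transfer from diazoacetone to a 1,1-disubstituted enyne. The enyne comes from PhMgBr, 1,6-dibromohexane and 2-methylbut-1-en-3-yne.
5. Ring order: the cyclopropane is made first (step 4), and the dioxane is then made at its expense (step 5). No other ring is formed.

Assumption: the hemiketal/ketal carbon C3 of 12 and 13 is an anomeric mixture that converges in cation 15, so it is written without a descriptor.

## Route

Step 1
Reactants: 1 phenylmagnesium bromide; 2 1,6-dibromohexane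
Product: 3 (6-bromohexyl)benzene
Conditions: Li2CuCl4 (3 mol %), THF, 0 °C to rt; 2 in threefold excess (recovered by distillation)
Reagents that add atoms: none
Why: Copper-catalysed Kumada/Kochi-type coupling of an aryl Grignard reagent with a primary bromide, in which the excess of 2 suppresses diarylation and no stereocentre is involved.

Step 2
Reactants: 4 2-methylbut-1-en-3-yne; 3 (6-bromohexyl)benzene
Product: 6 2-methyl-10-phenyldec-1-en-3-yne, via lithium acetylide 5 (not isolated)
Conditions: n-BuLi, THF, −78 °C; then 3, DMPU, −78 °C to rt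
Reagents that add atoms: none
Why: Standard acetylide alkylation (SN2 of a lithium acetylide on a primary bromide in a dipolar cosolvent), which leaves the isopropenyl group untouched.

Step 3
Reactants: 7 acetyl chloride; 8 (trimethylsilyl)diazomethane
Product: 9 1-diazopropan-2-one (diazoacetone)
Conditions: MeCN/THF 1:1, 0 °C; used as a CH2Cl2 solution
Reagents that add atoms: none
Why: Arndt–Eistert-type acylation of a diazoalkane, in which the acid chloride acylates the diazo carbon and chloride removes the silyl group.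

Step 4
Reactants: 6 2-methyl-10-phenyldec-1-en-3-yne; 9 1-diazopropan-2-one
Product: 10 1-[(1R,2R)-2-methyl-2-(8-phenyloct-1-yn-1-yl)cyclopropyl]ethan-1-one (acetyl trans to alkynyl)
Conditions: [Ru((S)-Ph-pheox)(NCMe)4]PF6 (2 mol %; Ph-pheox = ortho-metalated 2,4-diphenyl-4,5-dihydrooxazole), CH2Cl2, 0 °C, slow addition of 9; minor cis isomer removed on silica
Reagents that add atoms: none
Why: Catalytic asymmetric metal-carbene cyclopropanation of the electron-rich alkene of a conjugated enyne, in which the chiral ruthenium carbene fixes C1 and turns the acetyl group away from the rod-like π-substituent, so the quaternary C2 is set as R in the trans isomer (the cis isomer has the opposite C2 and must be removed).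

Step 5
Reactants: 10 1-[(1R,2R)-2-methyl-2-(8-phenyloct-1-yn-1-yl)cyclopropyl]ethan-1-one
Product: 12 (6R)-3,6-dimethyl-6-(8-phenyloct-1-yn-1-yl)-1,2-dioxan-3-ol, via hydroperoxy ketone 11 (not isolated)
Conditions: anhydrous H2O2 (2 M in Et2O, 5 equiv), Sc(OTf)3 (10 mol %), CH2Cl2, −20 °C to rt; aq. NaHCO3 work-up
Reagents that add atoms: hydrogen peroxide, OO
Why: Proposed new method: Sc(OTf)3 binds the ketone and polarises the C1–C2 bond of this donor–acceptor cyclopropane, external H2O2 attacks the quaternary propargylic carbon from the rear (loose SN2, inversion, which sets C6), the scandium enolate is protonated, and the γ-hydroperoxy ketone 11 closes on its own carbonyl, so all three cyclopropane carbons end up in the six-membered peroxide; the closest known reaction types are the Lewis-acid opening of donor–acceptor cyclopropane diesters by alkyl hydroperoxides, the invertive perhydrolysis of 2,2-disubstituted oxetanes and epoxides, and the Cloke–Wilson ring expansion of cyclopropyl ketones.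

Step 6
Reactants: 12 (6R)-3,6-dimethyl-6-(8-phenyloct-1-yn-1-yl)-1,2-dioxan-3-ol
Product: 13 (6R)-3,6-dimethyl-6-(8-phenyloct-1-yn-1-yl)-1,2-dioxan-3-yl acetate
Conditions: Ac2O, pyridine, 4-(dimethylamino)pyridine (10 mol %), CH2Cl2, 0 °C to rt
Reagents that add atoms: acetic anhydride, CC(=O)OC(C)=O
Why: Nucleophile-catalysed O-acylation of the peroxyhemiketal hydroxyl, a known way to activate 1,2-dioxan-3-ols, which does not touch C6.

Step 7
Reactants: 13 (6R)-3,6-dimethyl-6-(8-phenyloct-1-yn-1-yl)-1,2-dioxan-3-yl acetate; 14 allyltrimethylsilane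
Product: 16 (3R,6R)-3,6-dimethyl-6-(8-phenyloct-1-yn-1-yl)-3-(prop-2-en-1-yl)-1,2-dioxane, via peroxycarbenium triflate 15 (not isolated)
Conditions: 14 (3 equiv), TMSOTf (20 mol %), CH2Cl2, −78 °C
Reagents that add atoms: none
Why: Hosomi–Sakurai allylation of a cyclic peroxycarbenium ion (known for dioxanyl acetates), in which the half-chair places the C6 methyl equatorial and the much smaller alkynyl group axial, and stereoelectronically preferred axial attack puts the allyl group cis to the C6 methyl and trans to the alkynyl chain, which sets C3 (the minor epimer is removed on silica).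

Step 8
Reactants: 16 (3R,6R)-3,6-dimethyl-6-(8-phenyloct-1-yn-1-yl)-3-(prop-2-en-1-yl)-1,2-dioxane
Product: 18 3-[(3S,6R)-3,6-dimethyl-6-(8-phenyloct-1-yn-1-yl)-1,2-dioxan-3-yl]propan-1-ol, via B-alkyl-9-BBN adduct 17 (not isolated)
Conditions: 9-BBN (1.2 equiv), THF, 0 °C to rt; then aq. NaOH, 30 % H2O2, 0 °C
Reagents that add atoms: hydrogen peroxide, OO
Why: Brown hydroboration–oxidation, in which 9-BBN adds to a terminal alkene far faster than to a hindered internal alkyne, and bis-tertiary dialkyl peroxides tolerate both the borane and alkaline H2O2 (the C3 descriptor changes by priority only).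

Step 9
Reactants: 18 3-[(3S,6R)-3,6-dimethyl-6-(8-phenyloct-1-yn-1-yl)-1,2-dioxan-3-yl]propan-1-ol
Product: 19 3-[(3R,6R)-3,6-dimethyl-6-(8-phenyloct-1-yn-1-yl)-1,2-dioxan-3-yl]propanoic acid
Conditions: TEMPO (2,2,6,6-tetramethylpiperidin-1-oxyl, 20 mol %), PhI(OAc)2 (2.5 equiv), MeCN/H2O 1:1, rt
Reagents that add atoms: water, O
Why: Oxoammonium-mediated oxidation of a primary alcohol through the aldehyde hydrate to the acid under near-neutral conditions that leave the alkyne and the O–O bond alone.

Step 10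
Reactants: 19 3-[(3R,6R)-3,6-dimethyl-6-(8-phenyloct-1-yn-1-yl)-1,2-dioxan-3-yl]propanoic acid
Product: 20 3-[(3R,6S)-3,6-dimethyl-6-(8-phenyloctyl)-1,2-dioxan-3-yl]propanoic acid
Conditions: KO2CN=NCO2K (30 equiv, in portions), AcOH (slow addition), MeOH/CH2Cl2, 0 °C to rt
Reagents that add atoms: none
Why: Diimide transfer hydrogenation takes the alkyne through the cis-alkene to the alkane without reducing the O–O bond, the standard way to saturate unsaturated cyclic peroxides, and both stereocentres are untouched (the C6 descriptor changes by priority only).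

## Compound list
1 | phenylmagnesium bromide | Br[Mg]c1ccccc1 | starting material
2 | 1,6-dibromohexane | BrCCCCCCBr | starting material
3 | (6-bromohexyl)benzene | BrCCCCCCc1ccccc1 | intermediate
4 | 2-methylbut-1-en-3-yne | C=C(C)C#C | starting material
5 | lithium 3-methylbut-3-en-1-yn-1-ide (not isolated) | [Li]C#CC(C)=C | intermediate
6 | 2-methyl-10-phenyldec-1-en-3-yne | C=C(C)C#CCCCCCCc1ccccc1 | intermediate
7 | acetyl chloride | CC(=O)Cl | starting material
8 | (trimethylsilyl)diazomethane | C[Si](C)(C)C=[N+]=[N-] | starting material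
9 | 1-diazopropan-2-one | CC(=O)C=[N+]=[N-] | intermediate
10 | 1-[(1R,2R)-2-methyl-2-(8-phenyloct-1-yn-1-yl)cyclopropyl]ethan-1-one | C[C@@]1(C#CCCCCCCc2ccccc2)C[C@H]1C(C)=O | intermediate
11 | (5R)-5-hydroperoxy-5-methyl-13-phenyltridec-6-yn-2-one (not isolated) | C[C@](OO)(C#CCCCCCCc1ccccc1)CCC(C)=O | intermediate
12 | (6R)-3,6-dimethyl-6-(8-phenyloct-1-yn-1-yl)-1,2-dioxan-3-ol (anomers at C3) | C[C@]1(C#CCCCCCCc2ccccc2)CCC(C)(O)OO1 | intermediate
13 | (6R)-3,6-dimethyl-6-(8-phenyloct-1-yn-1-yl)-1,2-dioxan-3-yl acetate (anomers at C3) | C[C@]1(C#CCCCCCCc2ccccc2)CCC(C)(OC(C)=O)OO1 | intermediate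
14 | allyltrimethylsilane | C=CC[Si](C)(C)C | starting material
15 | (6R)-3,6-dimethyl-6-(8-phenyloct-1-yn-1-yl)-1,2-dioxan-3-ylium triflate, C3=O2 peroxycarbenium ion (not isolated) | C[C@]1(C#CCCCCCCc2ccccc2)CCC(C)=[O+]O1.[O-]S(=O)(=O)C(F)(F)F | intermediate
16 | (3R,6R)-3,6-dimethyl-6-(8-phenyloct-1-yn-1-yl)-3-(prop-2-en-1-yl)-1,2-dioxane (methyl groups trans) | C[C@]1(C#CCCCCCCc2ccccc2)CC[C@](C)(CC=C)OO1 | intermediate
17 | 9-{3-[(3S,6R)-3,6-dimethyl-6-(8-phenyloct-1-yn-1-yl)-1,2-dioxan-3-yl]propyl}-9-borabicyclo[3.3.1]nonane (not isolated) | C[C@]1(C#CCCCCCCc2ccccc2)CC[C@](C)(CCCB3C4CCCC3CCC4)OO1 | intermediate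
18 | 3-[(3S,6R)-3,6-dimethyl-6-(8-phenyloct-1-yn-1-yl)-1,2-dioxan-3-yl]propan-1-ol | C[C@]1(C#CCCCCCCc2ccccc2)CC[C@](C)(CCCO)OO1 | intermediate
19 | 3-[(3R,6R)-3,6-dimethyl-6-(8-phenyloct-1-yn-1-yl)-1,2-dioxan-3-yl]propanoic acid | C[C@]1(C#CCCCCCCc2ccccc2)CC[C@](C)(CCC(=O)O)OO1 | intermediate
20 | 3-[(3R,6S)-3,6-dimethyl-6-(8-phenyloctyl)-1,2-dioxan-3-yl]propanoic acid | C[C@]1(CCCCCCCCc2ccccc2)CC[C@](C)(CCC(=O)O)OO1 | target

## Step count and risks
- Total steps: 10.
- Longest linear sequence: 9 (steps 1, 2 and 4–10). Step 3 is a one-step side branch.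

**Step 5 (the new ring expansion).**
- Failure modes:
  - A single ketone may activate the ring too weakly.
  - The carbonyl oxygen may close first, giving the Cloke–Wilson dihydrofuran.
  - Full ionisation would erode the ee.
  - Baeyer–Villiger oxidation of the ketone may compete.
- The fallback uses known chemistry only. It sets out from 10 and returns at 12.
- Acid-catalysed hydrolytic opening of the cyclopropyl ketone (cat. TfOH, HFIP/H2O) gives 5-hydroxy-5-methyl-13-phenyltridec-6-yn-2-one F1.
- Classical SN1 perhydrolysis of this tertiary propargylic alcohol (50 % H2O2, cat. H2SO4, 0 °C) gives racemic 3,6-dimethyl-6-(8-phenyloct-1-yn-1-yl)-1,2-dioxan-3-ol F2.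
- F2 is resolved by preparative chiral-phase SFC to give 12. Stereospecificity is given up in exchange for a resolution.

**Step 4 (asymmetric cyclopropanation).**
- Failure modes:
  - Methyl/alkynyl discrimination may be weak, giving low dr.
  - The ee with a diazoketone may be lower than with diazoesters.
  - The sense of induction on this enyne is unverified; the antipodal catalyst is equally available.
- The fallback takes the relative configuration from alkene geometry instead. It sets out from 3 and returns at 10.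
- Commercial (E)-3-methylpent-2-en-4-yn-1-ol F3 is converted to its dianion (2 equiv n-BuLi, THF/DMPU) and alkylated with 3 to give (E)-3-methyl-11-phenylundec-2-en-4-yn-1-ol F4.
- Charette asymmetric Simmons–Smith cyclopropanation follows (Et2Zn/CH2I2 and (4S,5S)-2-butyl-N,N,N',N'-tetramethyl-1,3,2-dioxaborolane-4,5-dicarboxamide). It gives [(1R,2R)-2-methyl-2-(8-phenyloct-1-yn-1-yl)cyclopropyl]methanol F5.
- Dess–Martin oxidation gives (1R,2R)-2-methyl-2-(8-phenyloct-1-yn-1-yl)cyclopropane-1-carbaldehyde F6.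
- MeMgBr then gives 1-[(1R,2R)-2-methyl-2-(8-phenyloct-1-yn-1-yl)cyclopropyl]ethan-1-ol F7, and a second Dess–Martin oxidation gives 10.

**Step 7 (allylation).**
- Failure modes:
  - Allylsilane may capture 15 too slowly, so the cation fragments or the propargylic C6–O bond ionises.
  - The dr may be modest.
- The fallback uses a far more nucleophilic two-carbon donor followed by a one-carbon homologation. It also bypasses steps 8 and 9. It sets out from 13 and returns at 19.
- Mukaiyama-type addition of commercial 1-(tert-butyldimethylsilyloxy)-1-methoxyethene F8 (cat. TMSOTf, −78 °C) gives methyl 2-[(3R,6R)-3,6-dimethyl-6-(8-phenyloct-1-yn-1-yl)-1,2-dioxan-3-yl]acetate F9.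
- LiOH gives 2-[(3R,6R)-3,6-dimethyl-6-(8-phenyloct-1-yn-1-yl)-1,2-dioxan-3-yl]acetic acid F10.
- Oxalyl chloride gives the acid chloride 2-[(3R,6R)-3,6-dimethyl-6-(8-phenyloct-1-yn-1-yl)-1,2-dioxan-3-yl]acetyl chloride F11.
- Compound 8 converts F11 into 1-diazo-3-[(3R,6R)-3,6-dimethyl-6-(8-phenyloct-1-yn-1-yl)-1,2-dioxan-3-yl]propan-2-one F12.
- Wolff rearrangement (AgO2CPh, Et3N, THF/H2O) gives 19.

## Further compounds
F1 | step 5 | 5-hydroxy-5-methyl-13-phenyltridec-6-yn-2-one | CC(=O)CCC(C)(O)C#CCCCCCCc1ccccc1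
F2 | step 5 | racemic 3,6-dimethyl-6-(8-phenyloct-1-yn-1-yl)-1,2-dioxan-3-ol | CC1(C#CCCCCCCc2ccccc2)CCC(C)(O)OO1
F3 | step 4 | (E)-3-methylpent-2-en-4-yn-1-ol | OC/C=C(C)/C#C
F4 | step 4 | (E)-3-methyl-11-phenylundec-2-en-4-yn-1-ol | OC/C=C(C)/C#CCCCCCCc1ccccc1
F5 | step 4 | [(1R,2R)-2-methyl-2-(8-phenyloct-1-yn-1-yl)cyclopropyl]methanol | C[C@@]1(C#CCCCCCCc2ccccc2)C[C@H]1CO
F6 | step 4 | (1R,2R)-2-methyl-2-(8-phenyloct-1-yn-1-yl)cyclopropane-1-carbaldehyde | C[C@@]1(C#CCCCCCCc2ccccc2)C[C@H]1C=O
F7 | step 4 | 1-[(1R,2R)-2-methyl-2-(8-phenyloct-1-yn-1-yl)cyclopropyl]ethan-1-ol (carbinol epimers) | C[C@@]1(C#CCCCCCCc2ccccc2)C[C@H]1C(C)O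
F8 | step 7 | 1-(tert-butyldimethylsilyloxy)-1-methoxyethene | C=C(OC)O[Si](C)(C)C(C)(C)C
F9 | step 7 | methyl 2-[(3R,6R)-3,6-dimethyl-6-(8-phenyloct-1-yn-1-yl)-1,2-dioxan-3-yl]acetate | C[C@]1(C#CCCCCCCc2ccccc2)CC[C@](C)(CC(=O)OC)OO1
F10 | step 7 | 2-[(3R,6R)-3,6-dimethyl-6-(8-phenyloct-1-yn-1-yl)-1,2-dioxan-3-yl]acetic acid | C[C@]1(C#CCCCCCCc2ccccc2)CC[C@](C)(CC(=O)O)OO1
F11 | step 7 | 2-[(3R,6R)-3,6-dimethyl-6-(8-phenyloct-1-yn-1-yl)-1,2-dioxan-3-yl]acetyl chloride | C[C@]1(C#CCCCCCCc2ccccc2)CC[C@](C)(CC(=O)Cl)OO1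
F12 | step 7 | 1-diazo-3-[(3R,6R)-3,6-dimethyl-6-(8-phenyloct-1-yn-1-yl)-1,2-dioxan-3-yl]propan-2-one | C[C@]1(C#CCCCCCCc2ccccc2)CC[C@](C)(CC(=O)C=[N+]=[N-])OO1
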